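**Plan**
- Retrosynthesis: both aryl–CH2 bonds are cut first, giving an aryl Grignard reagent and the (3R,4R)-bis(tosyloxymethyl)oxolane. The two CH2OTs arms are traced back to acyl groups, and then C2–C3 and C4–C5 of the oxolane are cut together.
- Enabling feature: ring oxygen O1 lies between two unsubstituted methylenes (C2H2 and C5H2), so C2–O1–C5 is the parent carbonyl ylide CH2=O(+)–CH2(−). C3–C4, with its two trans carbon arms, is an E-butenedioyl unit.
- Forward: the oxolane, the only non-aromatic ring, is made in one (3+2) cycloaddition of that ylide to a fumaric bis-imide. The auxiliaries are then reduced off, the diol is activated, and the two veratryl rings are attached last.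
- Stereochemistry: trans follows from suprafacial addition to the E-alkene. Absolute 3R,4R comes from two identical (2S)-bornane-10,2-sultams that expose the same alkene face, and no later step touches C3 or C4.

Key step: step 3

Assumption: the ylide is taken to follow the topicity established for uncatalysed cycloadditions of N-enoyl bornane-10,2-sultams (Cα-re in the 2R series, Cα-si in the 2S series); Cα-si bonding on the fumarate corresponds to 3R,4R in the oxolane (Cα-re would give 3S,4S), so the (2S)-auxiliary is used.

Step 1
Reactants: 1 (2S)-bornane-10,2-sultam [(+)-camphorsultam, 2 equiv]; 2 fumaryl chloride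
Product: 4 N,N'-fumaroylbis[(2S)-bornane-10,2-sultam], via sodium sultamide 3 (not isolated)
Conditions: NaH (2.1 equiv), toluene, 0 °C → rt; then 2 (1 equiv), rt; recrystallise
Reagents that add atoms: none
Why: N-acylation of a sulfonamide anion by an acid chloride, in which the deprotonated sultam nitrogen is the only nucleophile present, both acyl chloride termini react alike, and the E-alkene is untouched, so no stereocentre is made or disturbed.

Step 2
Reactants: 5 (trimethylsilyl)methanol
Product: 6 chloromethyl (trimethylsilyl)methyl ether
Conditions: (CH2O)n, HCl (g), CH2Cl2, 0 °C; dry (CaCl2); distil under reduced pressure (closed apparatus, α-chloro ether)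
Reagents that add atoms: paraformaldehyde (as the formaldehyde unit), C=O; hydrogen chloride, Cl
Why: Chloromethylation of an alcohol with formaldehyde and dry HCl is the standard entry to α-chloro ethers, and the Si–CH2 bond should tolerate cold anhydrous HCl because chloride is too poor a silaphile to trigger desilylation.

Step 3
Reactants: 4 N,N'-fumaroylbis[(2S)-bornane-10,2-sultam]; 6 chloromethyl (trimethylsilyl)methyl ether (3 equiv)
Product: 8 (3R,4R)-tetrahydrofuran-3,4-diylbis[(2S)-bornane-10,2-sultam-N-ylmethanone], via parent carbonyl ylide 7 (not isolated)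
Conditions: CsF (dried, 4 equiv), MeCN–CH2Cl2, rt, slow addition of 6; recrystallise or chromatograph to a single diastereomer
Reagents that add atoms: none
Why: Fluoride attacks silicon of 6 while chloride leaves from the other carbon (1,3-elimination), releasing CH2=O(+)–CH2(−) 7, a four-π-electron dipole whose high HOMO is matched to the low LUMO of the doubly acylated alkene of 4. The closest known reaction type is the fluoride-triggered generation of this same non-stabilised ylide and its 1,3-dipolar cycloaddition to fumarates, maleates and acrylates, and N-enoyl sultams are established dipolarophiles for nitrile oxides, diazoalkanes and azomethine ylides. The oxolane closes in one concerted [π4s+π2s] event in which C2–C3 and C4–C5 form together, so there is no separate exo or endo ring closure. The relative configuration of C3 and C4 is set by suprafacial addition to the E-alkene, which can only deliver the trans ring. The absolute configuration is set by the auxiliaries: with each SO2/C=O pair anti and each C=O/C=C pair s-cis, both (2S)-sultams leave the Cα-si face open on the same side of the C2-symmetric alkene, and bonding there gives 3R and 4R. Only π-facial selectivity is needed, because dipole and dipolarophile are both symmetric (no regio- or endo/exo question), and the diastereomer from the opposite face can be removed from the crystalline adduct before the auxiliaries are cleaved.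

Step 4
Reactants: 8 (3R,4R)-tetrahydrofuran-3,4-diylbis[(2S)-bornane-10,2-sultam-N-ylmethanone]
Product: 9 (3S,4S)-tetrahydrofuran-3,4-diyldimethanol [trans-3,4-bis(hydroxymethyl)tetrahydrofuran]
Conditions: LiAlH4 (excess), THF, 0 °C → rt; Na2SO4·10H2O quench, filter; H2O/CH2Cl2 partition (1 recovered from the organic layer, 9 from the aqueous layer)
Reagents that add atoms: none
Why: In this reductive cleavage of an N-acyl sultam with hydride, the imide-like carbonyls are reduced to primary alcohols faster than they enolise, so C3 and C4 keep their geometry (the descriptor becomes S only through a change in CIP ranking) and the LiAlH4-stable sultam is released intact.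

Step 5
Reactants: 9 (3S,4S)-tetrahydrofuran-3,4-diyldimethanol
Product: 10 (3R,4R)-tetrahydrofuran-3,4-diylbis(methylene) bis(4-methylbenzenesulfonate)
Conditions: TsCl (2.5 equiv), Et3N, DMAP (cat.), CH2Cl2, 0 °C → rt
Reagents that add atoms: p-toluenesulfonyl chloride, Cc1ccc(cc1)S(=O)(=O)Cl
Why: O-Sulfonylation of two primary alcohols breaks no bond at C3 or C4 (the descriptor returns to R by ranking only), and self-etherification of the monotosylate is disfavoured because it would need a strained trans-fused 3,7-dioxabicyclo[3.3.0]octane.

Step 6
Reactants: 10 (3R,4R)-tetrahydrofuran-3,4-diylbis(methylene) bis(4-methylbenzenesulfonate); 11 4-bromo-1,2-dimethoxybenzene (5 equiv)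
Product: 13 (3R,4R)-3,4-bis(3,4-dimethoxybenzyl)tetrahydrofuran, via 3,4-dimethoxyphenylmagnesium bromide 12 (not isolated)
Conditions: 11, Mg, THF, reflux; then 10, Li2CuCl4 (10 mol %), THF, −20 °C → rt
Reagents that add atoms: none
Why: In this copper-catalysed cross-coupling of a Grignard reagent with a primary alkyl sulfonate (Kochi–Schlosser coupling), each aryl group is delivered by SN2 displacement at an exocyclic CH2, one carbon away from C3 and C4, so both stereocentres pass unchanged into 13 while the aryl methyl ethers and the ring ether are inert.

**Compound list**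
1 | (2S)-bornane-10,2-sultam | CC1(C)[C@H]2CC[C@@]13CS(=O)(=O)N[C@H]3C2 | starting material
2 | fumaryl chloride | O=C(Cl)/C=C/C(=O)Cl | starting material
3 | sodium salt of (2S)-bornane-10,2-sultam | CC1(C)[C@H]2CC[C@@]13CS(=O)(=O)[N-][C@H]3C2.[Na+] | intermediate
4 | N,N'-fumaroylbis[(2S)-bornane-10,2-sultam] | CC1(C)[C@H]2CC[C@@]13CS(=O)(=O)N(C(=O)/C=C/C(=O)N4[C@H]5C[C@@H]6CC[C@]5(C6(C)C)CS4(=O)=O)[C@H]3C2 | intermediate
5 | (trimethylsilyl)methanol | C[Si](C)(C)CO | starting material
6 | chloromethyl (trimethylsilyl)methyl ether | C[Si](C)(C)COCCl | intermediate
7 | parent carbonyl ylide, CH2=O(+)–CH2(−) | C=[O+][CH2-] | intermediate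
8 | (3R,4R)-tetrahydrofuran-3,4-diylbis[(2S)-bornane-10,2-sultam-N-ylmethanone] | CC1(C)[C@H]2CC[C@@]13CS(=O)(=O)N(C(=O)[C@H]7COC[C@@H]7C(=O)N4[C@H]5C[C@@H]6CC[C@]5(C6(C)C)CS4(=O)=O)[C@H]3C2 | intermediate
9 | (3S,4S)-tetrahydrofuran-3,4-diyldimethanol | OC[C@H]1COC[C@@H]1CO | intermediate
10 | (3R,4R)-tetrahydrofuran-3,4-diylbis(methylene) bis(4-methylbenzenesulfonate) | Cc1ccc(cc1)S(=O)(=O)OC[C@H]1COC[C@@H]1COS(=O)(=O)c1ccc(C)cc1 | intermediate
11 | 4-bromo-1,2-dimethoxybenzene | COc1ccc(Br)cc1OC | starting material
12 | 3,4-dimethoxyphenylmagnesium bromide | COc1ccc([Mg]Br)cc1OC | intermediate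
13 | (3R,4R)-3,4-bis(3,4-dimethoxybenzyl)tetrahydrofuran | COc1ccc(C[C@H]2COC[C@@H]2Cc2ccc(OC)c(OC)c2)cc1OC | target

Total step count: 6. Longest linear sequence: 5 steps (1 → 4 → 8 → 9 → 10 → 13; the branch from 5 through 6 is equally long).

**Steps most likely to fail**

Step 3.
- Risk: the short-lived ylide may collapse or oligomerise before the bulky, sparingly soluble dipolarophile traps it. Fluoride may slowly cleave the activated N-acyl bonds. A very small dipole with an early transition state may also discriminate poorly between the two alkene faces.
- Fallback (covalent resolution in place of induction, independent of the facial sense), setting out from 6: the same ylide is trapped with dimethyl fumarate (CsF, MeCN, rt) to give racemic dimethyl trans-tetrahydrofuran-3,4-dicarboxylate F1. Saponification (LiOH, THF–H2O) gives racemic trans-tetrahydrofuran-3,4-dicarboxylic acid F2. Oxalyl chloride with catalytic DMF gives racemic trans-tetrahydrofuran-3,4-dicarbonyl dichloride F3. Acylation of sodium sultamide 3 (from 1 and NaH) then gives 8 together with (3S,4S)-tetrahydrofuran-3,4-diylbis[(2S)-bornane-10,2-sultam-N-ylmethanone] F4. The two diastereomers are separated by crystallisation or chromatography, and the route is rejoined at 8.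

Step 6.
- Risk: the aryl Grignard reagent may attack sulfur of the sulfonate instead of carbon. The reaction may stall after the first substitution at these β-branched positions. Biaryl formation may consume the reagent.
- Fallback (polarity reversal), setting out from 10: a Finkelstein reaction (NaI, acetone, reflux) gives (3R,4R)-3,4-bis(iodomethyl)tetrahydrofuran F5. Insertion of activated zinc (Zn, LiCl, THF) gives (3R,4R)-3,4-bis[(iodozincio)methyl]tetrahydrofuran F6. Negishi coupling with 11 (Pd(OAc)2, SPhos, THF) forms the same two aryl–CH2 bonds and arrives at 13.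

Step 4.
- Risk: the small, very polar diol may be lost on the aluminium salts or in the aqueous phase, and reduction may stop short at one of the two hindered acyl groups.
- Fallback (hydrolysis first, then a boron-based reduction with a non-aqueous isolation), setting out from 8: LiOH/H2O2 (THF–H2O, 0 °C) frees the auxiliary, which is extracted from the basic phase. Acidification gives (3R,4R)-tetrahydrofuran-3,4-dicarboxylic acid F7. BH3·THF then reduces both acids, boron is removed by co-evaporation with methanol, and the route is rejoined at 9.

**Further compounds**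
F1 | step 3 | (±)-dimethyl trans-tetrahydrofuran-3,4-dicarboxylate (racemate, one enantiomer drawn) | COC(=O)[C@H]1COC[C@@H]1C(=O)OC
F2 | step 3 | (±)-trans-tetrahydrofuran-3,4-dicarboxylic acid (racemate, one enantiomer drawn) | OC(=O)[C@H]1COC[C@@H]1C(=O)O
F3 | step 3 | (±)-trans-tetrahydrofuran-3,4-dicarbonyl dichloride (racemate, one enantiomer drawn) | ClC(=O)[C@H]1COC[C@@H]1C(=O)Cl
F4 | step 3 | (3S,4S)-tetrahydrofuran-3,4-diylbis[(2S)-bornane-10,2-sultam-N-ylmethanone] | CC1(C)[C@H]2CC[C@@]13CS(=O)(=O)N(C(=O)[C@@H]7COC[C@H]7C(=O)N4[C@H]5C[C@@H]6CC[C@]5(C6(C)C)CS4(=O)=O)[C@H]3C2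
F5 | step 6 | (3R,4R)-3,4-bis(iodomethyl)tetrahydrofuran | IC[C@H]1COC[C@@H]1CI
F6 | step 6 | (3R,4R)-3,4-bis[(iodozincio)methyl]tetrahydrofuran | I[Zn]C[C@H]1COC[C@@H]1C[Zn]I
F7 | step 4 | (3R,4R)-tetrahydrofuran-3,4-dicarboxylic acid | OC(=O)[C@H]1COC[C@@H]1C(=O)O
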